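If more G was to buy a better excess of X over D, it first had to reach the solution, so I reckoned what the solid could deliver before I chose the next charge.

    Q + E + J → E + X (k1 = 1400 /M²/s)
    Q + E + L → E + D (k2 = 410 /M²/s)
    G ⇌ Q, rate k3*(cs3 - [Q]) while solid is left; crystals form when [Q] > cs3 (cs3 = 2.9 mM, k3 = 6.2 × 10⁻⁴ /s)
    E → Z (k4 = 5.7 × 10⁻⁴ /s)

| flask | J | G | E | L | time |
|---|---|---|---|---|---|
| larch | 0.050 M | 0.400 equiv | 0.11 mol% | 0.050 M | 10 min |
| alder | 0.050 M | 1.20 equiv | 0.11 mol% | 0.050 M | 10 min |
| birch | 0.050 M | 4.00 equiv | 0.11 mol% | 0.050 M | 10 min |
| cedar | 0.050 M | 10.0 equiv | 0.11 mol% | 0.050 M | 10 min |

- E is single-handed; J and L are mirror images of each other, charged as a racemate, each of them at the stated concentration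
- solid, in amounts per volume of the solution: G
- at the start none of G is in solution
- an excess is the difference of the two amounts in percent of their sum
- "hardly changes" means that all values lie within two and a half points (for a concentration: within two and a half percent of the largest)
- run time (larch): 10 min

* excess of X over D at the end for larch, alder, birch, cedar, in this order
* how that number moves from the first to the last of them (falls all the way / rises, then falls / rises all the way / falls, then rises / hardly changes)

G enters the solution at the dissolution coefficient times the gap between the solubility and the concentration of Q, and while solid is left that law holds no term for the amount of solid. Q starts at zero, so the gap is widest at the start. I therefore carried one quantity, the dissolution ceiling: coefficient times solubility times run time, 1.08 mM, the Q delivered over the run at the widest gap. Control of the supply changes hands where the charge of G meets this ceiling. Larch has the smallest charge of the flasks, 20.0 mM, and the ceiling is far below it, so solid lasts through the run and the amount charged drops out of the supply.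

The ceiling also caps the product, since each X or D consumes one Q. It is 1.08% of the J and L together, so I took the concentrations of J and L as equal. Both steps share Q and E, so X and D then form in the ratio of their rate constants, the selectivity factor 3.41. That gave me an excess of 54.7% for larch, with no depletion of J counted, and the same reckoning for alder, birch and cedar, so I expected a row that hardly changes. I decided that the next run would carry larch's charge of G.

The forecast gave 54.6%, 54.6%, 54.6% and 54.6%, a row that hardly changes, holding that “Dissolution does not depend on how much solid is present”.

The simulation gave 54.6%, 54.6%, 54.6% and 54.6% from larch to cedar, so the excess hardly changes. In cedar the local order of the excess in equivalents of G was 0. Larch's ceiling is 5.40% of its charge, and 95.1% of its G stood undissolved at 10.0 min. The same ceiling is 0.216% of cedar's charge of 500 mM, and 99.8% of cedar's G stood undissolved at 10.0 min.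

The numbers are invented, and the outcome is calculated.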